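Remark on the chemistry: the target has no stereocentre, and its only non-aromatic double bond carries two identical methyl groups, so no configuration has to be set. The formulae of 9, 13 and 14 were checked atom by atom against the chromone numbering of the target and needed no correction; the improvement made is in how 9 is reached.

## Structural features

The target is an isoflavone: a benzene ring A fused to a 4-pyranone ring C (together a chromen-4-one), with ring B attached by a single bond from C3 to C1′. Ring A has a phloroglucinol pattern, with hydroxyls on C5 and C7, the ring oxygen O1 on C8a, a 3-hydroxy-3-methylbutyl chain on C6 between the two hydroxyls, and hydrogen on C8. Ring B is a resorcinol with hydroxyls on C2′ and C4′ and a prenyl group on C3′ between them. With no stereocentre present, the problem is one of regiochemistry only. The fragile groups are the prenyl alkene and the tertiary alcohol: each sits ortho to two phenols and would close to a 2,2-dimethylchroman under strong Brønsted or Lewis acid. The alkene also excludes hydrogenolysis, and the pyranone is opened by hard nucleophiles. The real difficulty is to place three things without ambiguity: the side chain on C6 and not C8, the prenyl group on C3′ and not C5′, and ring B on C3 and not C2. The key step uses the fact that C4 is a carbonyl carbon on C4a, ortho to the oxygen-bearing C8a. The atoms O1–C8a–C4a–C4 are therefore those of a salicylaldehyde, and O1–C2 and C3–C4 can be made by adding the two carbons of an alkyne across the phenolic O–H and the formyl C–H.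

## Logic of the disconnections

16 to 15. The four phenolic O–H bonds are traced back to four methoxymethyl acetals. This acetal is removed by dilute acid, needs neither hydrogen nor a strong Lewis acid, and its oxygen atoms direct both ring metalations earlier in the route. The forward step must use acid mild enough that the tertiary alcohol and the prenyl group do not cyclise onto the freed phenols.

15 to 14. A trimethylsilyl group is placed on C2 (C2–Si bond cut in the forward sense). It is there only to decide which alkyne carbon ends up next to O1 in the annulation. The forward step must remove it without nucleophilic opening of ring C.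

14 to 9 and 13. The bonds C3–C4 and O1–C2 are cut, which opens ring C and divides the molecule into two arenes of similar size, each already carrying all its substituents. The forward step must insert 13 in one orientation (aryl carbon to C4, silyl carbon to O1). It must leave the prenyl alkene, the acetals and the tertiary alcohol alone, and it must find only one free phenol in 9. That phenol is the one para to the side chain, so the chain ends on C6 and not on C8.

13 to 11 and 12. The aryl–alkynyl bond is cut. The forward step is a standard cross-coupling of an aryl iodide with a terminal alkyne and makes no unusual demand.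

11 to 5 (through 10). The C–I bond is cut. The two ring C–H bonds next to an acetal oxygen in 5 are equivalent, so directed metalation can give only one iodide. The forward step must metalate the ring faster than it deprotonates the benzylic and allylic CH2.

9 to 8. The bond between the ring and the formyl carbon is cut. Because 8 is symmetric, both positions ortho to its free hydroxyl give the same aldehyde, and only that hydroxyl can direct the formylation. The forward step must stop at the mono-aldehyde.

8 to 6 (through 7). The aryl C–O bond para to the side chain is cut. In 6 this carbon carries the only ring hydrogen without an ortho neighbour, so a sterically controlled C–H borylation followed by oxidation reaches it alone. This avoids having to distinguish the three hydroxyls of a phloroglucinol aldehyde by selective protection, and it lets ring A and ring B both start from 5. The forward step must tolerate the free tertiary hydroxyl.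

6 to 5. The tertiary C–O bond is cut. The forward step is a Markovnikov hydration of the trisubstituted alkene under conditions that spare the acetals.

5 to 2 and 3 (through 4). The aryl–CH2 bond is cut at the carbon between the two acetal oxygens, the most acidic and best coordinated site of 2. The forward step must alkylate at the primary carbon of 3 and not at its tertiary end.

2 to 1. The two O–acetal bonds are cut; the forward step is a double O-alkylation.

## Other disconnections considered

Alternative 1: The two bonds at the carbonyl carbon, C4–C4a and C3–C4, are cut, so that C4 comes from carbon monoxide.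
- Forward step: Pd(PPh3)4 would take the aryl iodide A2 through oxidative addition and CO insertion to an aroyl palladium species. The vinyl stannane A3 would intercept it to give the open-chain enone A1. Fluoride would then free the C8a phenol, which closes ring C by conjugate addition and loss of ethanol.
- In its favour: ring B is bound to the future C3 before the coupling, so there is no question of orientation. On this point it is better than the chosen plan. Ring closure would give 15 directly with hydrogen on C2, so the end game is equal in length. A2 should be reachable from 8 by ortho-iodination and O-silylation.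
- Against it here: the iodide carbon of A2 lies between two oxygen substituents on an electron-rich ring. The aroyl palladium intermediate must then transmetalate with a hindered, 1,1-disubstituted vinyl stannane, so direct coupling without CO and decarbonylation are likely to compete. A3 is an acid-sensitive enol ether. It would need a regio- and stereocontrolled hydrostannation of an aryl ynol ether made from 11, which adds two or three steps and brings tin residues.
- Comparison: both plans use the same ring A phenol and ring B iodide. The chosen plan closes the ring in the coupling itself and joins two components instead of three. Alternative 1 is the more secure on regiochemistry and the less secure on reactivity, and it is longer by about two steps.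

Alternative 2: Ring B is taken apart at C2′–C3′, C4′–C5′ and C1′–C2′ and is built last from acyclic pieces.
- Forward step: irradiation of the diazoketone A5 would trigger a Wolff rearrangement to the derived ketene, which adds the siloxyalkyne A6 in a [2+2] manner. Four-electron ring opening, six-electron ring closure and tautomerisation would give the phenol A4.
- In its favour: the ring B pattern (prenyl between two oxygens, hydrogen on C5′ and C6′) follows from the mechanism without any directed metalation. The C3–C1′ carbon is attached to the chromone from the start, so the isoflavone regiochemistry is not in question. On both points it is better than the chosen plan. It forms three bonds and a ring in one operation against two bonds and a ring. The end game after the key step (fluoride, then acid) is equal in length.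
- Against it here: A5 holds a chromone, which absorbs light and accepts nucleophiles, next to a diazoketone. A6 is moisture-sensitive and needs its own synthesis. The ring A and ring C part would have to come from a fully protected chromone-3-carbaldehyde, whose usual preparation with a chloroiminium reagent is hard on methoxymethyl acetals. A4 carries three kinds of protecting group.
- Comparison: the alternative is stronger on regiochemical certainty and weaker on functional-group tolerance and on length; it is estimated at six or more steps longer.

Alternative 3: The bonds O1–C8a, C4–C4a and O1–C2 are cut, so that ring A enters as an aryne and ring B with C2, C3 and C4 as an acrylic acid.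
- Forward step: CsF would trigger 1,2-elimination of the ortho-silylaryl triflate A8 across C4a and C8a. The carboxylate of A9 would add at C8a, the carbon remote from the C5 acetal oxygen. The aryl anion at C4a would take the acyl group through a four-membered transition state. The phenoxide so formed would add at C2 and expel methoxide to give A7.
- In its favour: three bonds and ring C form without a transition metal. C2 carries hydrogen at once, and the remaining acetal and silyl groups should fall in one acid step, so the end game is one step shorter; here it is better than the chosen plan. The site of attack on a 3-alkoxyaryne has a firm electronic basis, so its regiochemical argument is at least equal to the analogy behind the chosen plan.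
- Against it here: A8 is a hexasubstituted benzene. Reaching it from 8 would take about five steps (protection of the tertiary alcohol, ortho-bromination, O-silylation with silyl migration to carbon, triflation). The aryl anion at C4a is flanked by an acetal and may be protonated by the acid before the acyl shift, which would stop at an aryl ester. A9 needs a ring B arylacetic ester, then formylation, O-methylation and saponification. Warm fluoride also threatens the triethylsilyl ether.
- Comparison: the chosen plan keeps ring A at the stage of a simple salicylaldehyde and ring B at an alkyne one step from the iodide. Alternative 3 has the more elegant ring closure and the shorter end game, but needs about five more steps overall and a less certain acyl transfer.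

Key step: step 8

## Route

Step 1
Reactants: 1 resorcinol
Product: 2 1,3-bis(methoxymethoxy)benzene
Conditions: MOMCl (2.5 equiv), i-Pr2NEt (3 equiv), CH2Cl2, 0 °C to rt
Reagents that add atoms: chloromethyl methyl ether, COCCl
Why: Double O-alkylation of the phenols by the reactive α-chloro ether under amine base (acetal protection); the acetal oxygens later direct both ring metalations.

Step 2
Reactants: 2 1,3-bis(methoxymethoxy)benzene; 3 1-bromo-3-methylbut-2-ene
Product: 5 1,3-bis(methoxymethoxy)-2-(3-methylbut-2-en-1-yl)benzene, via 2,6-bis(methoxymethoxy)phenyllithium 4 (not isolated)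
Conditions: n-BuLi (1.1 equiv), THF, 0 °C to rt; CuI (10 mol %), then 3, −78 °C to rt
Reagents that add atoms: none
Why: Directed ortho-metalation takes the C–H between the two acetal oxygens, the most acidic and doubly coordinated site, so 4 forms alone. Copper-catalysed allylic substitution on the primary bromide then occurs at the unhindered CH2 terminus and gives the linear prenyl arene.

Step 3
Reactants: 5 1,3-bis(methoxymethoxy)-2-(3-methylbut-2-en-1-yl)benzene
Product: 6 4-[2,6-bis(methoxymethoxy)phenyl]-2-methylbutan-2-ol
Conditions: Co(acac)2 (20 mol %), PhSiH3 (2 equiv), O2 (1 atm), THF, rt; aq. Na2S2O3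
Reagents that add atoms: dioxygen, O=O
Why: Mukaiyama hydration: hydrogen-atom transfer from a cobalt hydride to the trisubstituted alkene gives the tertiary radical, which is trapped by O2 and reduced by the silane to the Markovnikov alcohol. The arene and the acetals are inert to these neutral radical conditions.

Step 4
Reactants: 6 4-[2,6-bis(methoxymethoxy)phenyl]-2-methylbutan-2-ol
Product: 8 4-(3-hydroxy-3-methylbutyl)-3,5-bis(methoxymethoxy)phenol, via aryl pinacol boronate 7 (not isolated)
Conditions: [Ir(OMe)(cod)]2 (1.5 mol %), 4,4′-di-tert-butyl-2,2′-bipyridine (3 mol %), B2pin2 (1.5 equiv), THF, 80 °C; then aq. NaOH, H2O2, THF, 0 °C to rt; aq. NH4Cl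
Reagents that add atoms: bis(pinacolato)diboron, CC1(C)OB(OC1(C)C)B1OC(C)(C)C(C)(C)O1 (supplies the boryl group of 7); hydrogen peroxide, OO (supplies the phenol oxygen of 8)
Why: Iridium-catalysed aromatic C–H borylation is sterically controlled and in this 1,2,3-trisubstituted arene reaches only the C–H without an ortho neighbour, which is para to the side chain. The tertiary hydroxyl is expected to be borylated reversibly at most and freed on work-up. Basic peroxide then turns C–B into C–OH at the same carbon (one-pot borylation and oxidation).

Step 5
Reactants: 8 4-(3-hydroxy-3-methylbutyl)-3,5-bis(methoxymethoxy)phenol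
Product: 9 2-hydroxy-5-(3-hydroxy-3-methylbutyl)-4,6-bis(methoxymethoxy)benzaldehyde
Conditions: MgCl2 (3 equiv), Et3N (5 equiv), (CH2O)n (6 equiv), MeCN, 75 °C; aq. NH4Cl
Reagents that add atoms: paraformaldehyde (formaldehyde), C=O
Why: Magnesium-mediated ortho-formylation of a phenol (Casnati–Skattebøl formylation): the magnesium phenoxide delivers formaldehyde to the ortho carbon, and the hydroxymethyl intermediate is oxidised by a second formaldehyde through hydride transfer. Because 8 is symmetric, both ortho sites give the same aldehyde, and only the free hydroxyl para to the chain can direct, which fixes that oxygen as the future O1.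

Step 6
Reactants: 5 1,3-bis(methoxymethoxy)-2-(3-methylbut-2-en-1-yl)benzene
Product: 11 1-iodo-2,4-bis(methoxymethoxy)-3-(3-methylbut-2-en-1-yl)benzene, via prenylated aryllithium 10 (not isolated)
Conditions: s-BuLi (1.2 equiv), TMEDA (1.2 equiv), THF, −78 °C; I2 (1.3 equiv), −78 °C; aq. Na2S2O3
Reagents that add atoms: iodine, II
Why: Directed ortho-metalation at the ring C–H next to an acetal oxygen (the two such positions of 5 are equivalent), run cold so that the coordination-directed ring metalation outruns deprotonation of the benzylic and allylic CH2. The iodine quench of 10 at −78 °C is much faster than any addition of iodine to the trisubstituted alkene.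

Step 7
Reactants: 11 1-iodo-2,4-bis(methoxymethoxy)-3-(3-methylbut-2-en-1-yl)benzene; 12 ethynyltrimethylsilane
Product: 13 {[2,4-bis(methoxymethoxy)-3-(3-methylbut-2-en-1-yl)phenyl]ethynyl}trimethylsilane
Conditions: Pd(PPh3)2Cl2 (3 mol %), CuI (5 mol %), Et3N, THF, 50 °C
Reagents that add atoms: none
Why: Sonogashira coupling of an aryl iodide with a terminal alkyne; iodides couple at mild temperature even when electron-rich and ortho-substituted, and the C–Si bond, the acetals and the prenyl group are untouched.

Step 8
Reactants: 9 2-hydroxy-5-(3-hydroxy-3-methylbutyl)-4,6-bis(methoxymethoxy)benzaldehyde; 13 {[2,4-bis(methoxymethoxy)-3-(3-methylbut-2-en-1-yl)phenyl]ethynyl}trimethylsilane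
Product: 14 3-[2,4-bis(methoxymethoxy)-3-(3-methylbut-2-en-1-yl)phenyl]-6-(3-hydroxy-3-methylbutyl)-5,7-bis(methoxymethoxy)-2-(trimethylsilyl)-4H-chromen-4-one
Conditions: [Cp*RhCl2]2 (2.5 mol %), Cu(OAc)2 (anhydrous, 2.2 equiv), 1,2-dichloroethane, 80 °C, N2
Reagents that add atoms: none
Why: The rhodium acetate formed in the flask binds the phenoxide of 9 and then breaks the formyl C–H bond by concerted metalation–deprotonation, which gives an acyl rhodacycle of five ring atoms spanning O1, C8a, C4a and C4. Alkyne 13 inserts into the rhodium–acyl bond so that its aryl-bearing carbon joins C4 (new C3–C4 bond) while the silyl-bearing carbon stays on rhodium, giving an oxarhodacycle of seven ring atoms. Reductive elimination of C–O then forms O1–C2 and closes ring C as a six-membered pyranone, a formal [4+2] oxidative annulation, and Cu(OAc)2 takes the monovalent rhodium back to the trivalent state. The closest known reaction type is the rhodium-catalysed oxidative coupling of salicylaldehydes with internal alkynes to 2,3-disubstituted chromones; the orientation with an aryl silyl alkyne rests on analogy with heteroannulations of the Larock type, where the silyl group ends next to the heteroatom, and is not proven for this case. No stereocentre is formed. The step needs the insertion to go in one orientation, which the bulk of SiMe3 (it avoids the carbon where the new C–C bond forms) and the stabilisation of a carbon–metal bond by an α-silyl group should secure. It also needs a single site of C–O closure, which is secured because the only free phenol of 9 is the one para to the side chain, so only the 6-substituted chromone can form; the trisubstituted alkene, the acetals and the tertiary alcohol offer the acyl rhodium species no competing pathway. Any loss of the silyl group to the acetic acid set free would give 15 directly and is harmless.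

Step 9
Reactants: 14 3-[2,4-bis(methoxymethoxy)-3-(3-methylbut-2-en-1-yl)phenyl]-6-(3-hydroxy-3-methylbutyl)-5,7-bis(methoxymethoxy)-2-(trimethylsilyl)-4H-chromen-4-one
Product: 15 3-[2,4-bis(methoxymethoxy)-3-(3-methylbut-2-en-1-yl)phenyl]-6-(3-hydroxy-3-methylbutyl)-5,7-bis(methoxymethoxy)-4H-chromen-4-one
Conditions: Bu4NF (1.2 equiv), AcOH (1.5 equiv), THF, 0 °C to rt
Reagents that add atoms: none
Why: Protodesilylation of an α-oxygenated vinylsilane: fluoride attacks silicon and the C2 carbanion equivalent, stabilised by the ring oxygen and the electron-poor pyranone, is protonated by the acetic acid buffer. Buffering keeps the medium from becoming basic enough to open ring C; the acetals, the alkene and the tertiary alcohol are inert.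

Step 10
Reactants: 15 3-[2,4-bis(methoxymethoxy)-3-(3-methylbut-2-en-1-yl)phenyl]-6-(3-hydroxy-3-methylbutyl)-5,7-bis(methoxymethoxy)-4H-chromen-4-one
Product: 16 3-[2,4-dihydroxy-3-(3-methylbut-2-en-1-yl)phenyl]-5,7-dihydroxy-6-(3-hydroxy-3-methylbutyl)-4H-chromen-4-one
Conditions: HCl (about 1 M in MeOH), THF cosolvent, rt to 40 °C, monitored; aq. NaHCO3
Reagents that add atoms: none
Why: Acid-catalysed acetal exchange with methanol removes all four methoxymethyl groups as dimethoxymethane. Dilute acid at or just above room temperature should stay below the point at which the tertiary alcohol ionises or the prenyl alkene is protonated, so chroman formation should not compete.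

## Compound list

1 | resorcinol (benzene-1,3-diol) | Oc1cccc(O)c1 | starting material
2 | 1,3-bis(methoxymethoxy)benzene | COCOc1cccc(OCOC)c1 | intermediate
3 | 1-bromo-3-methylbut-2-ene | CC(C)=CCBr | starting material
4 | 2,6-bis(methoxymethoxy)phenyllithium | [Li]c1c(OCOC)cccc1OCOC | intermediate (not isolated)
5 | 1,3-bis(methoxymethoxy)-2-(3-methylbut-2-en-1-yl)benzene | COCOc1cccc(OCOC)c1CC=C(C)C | intermediate
6 | 4-[2,6-bis(methoxymethoxy)phenyl]-2-methylbutan-2-ol | COCOc1cccc(OCOC)c1CCC(C)(C)O | intermediate
7 | 4-[2,6-bis(methoxymethoxy)-4-(4,4,5,5-tetramethyl-1,3,2-dioxaborolan-2-yl)phenyl]-2-methylbutan-2-ol | COCOc1cc(B2OC(C)(C)C(C)(C)O2)cc(OCOC)c1CCC(C)(C)O | intermediate (not isolated)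
8 | 4-(3-hydroxy-3-methylbutyl)-3,5-bis(methoxymethoxy)phenol | COCOc1cc(O)cc(OCOC)c1CCC(C)(C)O | intermediate
9 | 2-hydroxy-5-(3-hydroxy-3-methylbutyl)-4,6-bis(methoxymethoxy)benzaldehyde | O=Cc1c(O)cc(OCOC)c(CCC(C)(C)O)c1OCOC | intermediate
10 | [2,4-bis(methoxymethoxy)-3-(3-methylbut-2-en-1-yl)phenyl]lithium | [Li]c1ccc(OCOC)c(CC=C(C)C)c1OCOC | intermediate (not isolated)
11 | 1-iodo-2,4-bis(methoxymethoxy)-3-(3-methylbut-2-en-1-yl)benzene | Ic1ccc(OCOC)c(CC=C(C)C)c1OCOC | intermediate
12 | ethynyltrimethylsilane | C#C[Si](C)(C)C | starting material
13 | {[2,4-bis(methoxymethoxy)-3-(3-methylbut-2-en-1-yl)phenyl]ethynyl}trimethylsilane | C[Si](C)(C)C#Cc1ccc(OCOC)c(CC=C(C)C)c1OCOC | intermediate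
14 | 3-[2,4-bis(methoxymethoxy)-3-(3-methylbut-2-en-1-yl)phenyl]-6-(3-hydroxy-3-methylbutyl)-5,7-bis(methoxymethoxy)-2-(trimethylsilyl)-4H-chromen-4-one | COCOc1ccc(-c2c([Si](C)(C)C)oc3cc(OCOC)c(CCC(C)(C)O)c(OCOC)c3c2=O)c(OCOC)c1CC=C(C)C | intermediate
15 | 3-[2,4-bis(methoxymethoxy)-3-(3-methylbut-2-en-1-yl)phenyl]-6-(3-hydroxy-3-methylbutyl)-5,7-bis(methoxymethoxy)-4H-chromen-4-one | COCOc1ccc(-c2coc3cc(OCOC)c(CCC(C)(C)O)c(OCOC)c3c2=O)c(OCOC)c1CC=C(C)C | intermediate
16 | 3-[2,4-dihydroxy-3-(3-methylbut-2-en-1-yl)phenyl]-5,7-dihydroxy-6-(3-hydroxy-3-methylbutyl)-4H-chromen-4-one | CC(C)=CCc1c(O)ccc(-c2coc3cc(O)c(CCC(C)(C)O)c(O)c3c2=O)c1O | target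

## Step count and least certain steps

Total: 10 steps. Longest linear sequence: 8 steps (steps 1, 2, 3, 4, 5, 8, 9 and 10); the ring B branch (steps 6 and 7) leaves the main line at 5.

**Step 8 (key step).**
- What may go wrong: insertion of the alkyne in the reverse orientation, which would put ring B on C2. Other possible failures are loss of carbon monoxide from the acyl rhodium species before insertion (leading to benzofuran-type products), and copper-promoted desilylation and oxidative dimerisation of the alkyne. The orientation is supported only by analogy, and the acyl carbon is crowded by the neighbouring acetal.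
- First remedy within the same reaction: a bulkier cyclopentadienyl ligand ([RhCl(cod)]2 with 1,2,3,4-tetraphenylcyclopentadiene).
- Fallback: replace the annulation by a Suzuki–Miyaura coupling on a 3-iodochromone. It sets out from 9 and, for ring B, from 10 as generated from 5 in step 6, and comes back at 15.
  - Excess MeMgBr in THF at 0 °C adds to 9 to give the racemic benzylic alcohol 2-(1-hydroxyethyl)-4-(3-hydroxy-3-methylbutyl)-3,5-bis(methoxymethoxy)phenol F1.
  - MnO2 in CH2Cl2 oxidises it to the ortho-hydroxyacetophenone 1-[2-hydroxy-5-(3-hydroxy-3-methylbutyl)-4,6-bis(methoxymethoxy)phenyl]ethan-1-one F2.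
  - N,N-Dimethylformamide dimethyl acetal in toluene at 90 °C gives the enaminone (E)-3-(dimethylamino)-1-[2-hydroxy-5-(3-hydroxy-3-methylbutyl)-4,6-bis(methoxymethoxy)phenyl]prop-2-en-1-one F3.
  - Iodine and pyridine in CHCl3 close and iodinate it to 6-(3-hydroxy-3-methylbutyl)-3-iodo-5,7-bis(methoxymethoxy)-4H-chromen-4-one F4.
  - On the ring B side, 10 is quenched with 2-isopropoxy-4,4,5,5-tetramethyl-1,3,2-dioxaborolane instead of iodine to give 2-[2,4-bis(methoxymethoxy)-3-(3-methylbut-2-en-1-yl)phenyl]-4,4,5,5-tetramethyl-1,3,2-dioxaborolane F5.
  - Coupling of F4 with F5 (Pd(PPh3)4, aq. Na2CO3, 1,2-dimethoxyethane, 80 °C) gives 15, and step 10 follows; the iodine quench of step 6 and steps 7 and 9 are then not needed.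

**Step 4.**
- What may go wrong: slowing of the iridium cycle or consumption of the boron reagent by the free tertiary hydroxyl, and over-oxidation of the very electron-rich phenol by basic peroxide during the one-pot work-up.
- Fallback: protect first and isolate the boronate. It sets out from 6 and comes back at 8.
  - Et3SiOTf and 2,6-lutidine in CH2Cl2 give {[4-(2,6-bis(methoxymethoxy)phenyl)-2-methylbutan-2-yl]oxy}triethylsilane F6.
  - The same iridium borylation, now on a substrate without O–H, gives the isolated boronate {[4-(2,6-bis(methoxymethoxy)-4-(4,4,5,5-tetramethyl-1,3,2-dioxaborolan-2-yl)phenyl)-2-methylbutan-2-yl]oxy}triethylsilane F7.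
  - NaBO3 tetrahydrate in THF and water, a milder oxidant, gives 3,5-bis(methoxymethoxy)-4-{3-methyl-3-[(triethylsilyl)oxy]butyl}phenol F8.
  - Bu4NF in THF removes the silyl ether and returns 8.

**Step 6.**
- What may go wrong: deprotonation at the doubly activated benzylic and allylic CH2 instead of the ring, or attack of iodine on the alkene during the quench.
- Fallback: introduce iodine and the alkyne before the prenyl group. It sets out from 2 and comes back at 13.
  - N-Iodosuccinimide in MeCN iodinates 2 at the position ortho to one acetal oxygen and para to the other, giving 1-iodo-2,4-bis(methoxymethoxy)benzene F9.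
  - Sonogashira coupling with 12 under the conditions of step 7 gives {[2,4-bis(methoxymethoxy)phenyl]ethynyl}trimethylsilane F10.
  - s-BuLi and TMEDA at −78 °C metalate the carbon between the two acetal oxygens; CuBr·SMe2 and 3 then give 13.
  - No alkene is present when iodine is introduced, and the only acidic C–H left is the one that is wanted.

**Step 10.**
- What may go wrong: acid-promoted closure of the tertiary alcohol or of the prenyl group onto a neighbouring phenol, or methanolysis of the tertiary alcohol, before the last and most hindered acetals (on C2′ and C4′) are gone.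
- Fallback: exchange the acetals for silyl ethers without a Brønsted acid. It sets out from 15 and comes back at 16.
  - Me3SiOTf and 2,2′-bipyridyl in MeCN at 0 °C convert the four aryl acetals into aryl trimethylsilyl ethers and silylate the tertiary hydroxyl, giving 3-{3-(3-methylbut-2-en-1-yl)-2,4-bis[(trimethylsilyl)oxy]phenyl}-6-{3-methyl-3-[(trimethylsilyl)oxy]butyl}-5,7-bis[(trimethylsilyl)oxy]-4H-chromen-4-one F11.
  - Aqueous citric acid in THF and MeOH at rt hydrolyses all five silyl ethers to 16 at a pH far milder than that of step 10.

## Further compounds

F1 | step 8 | 2-(1-hydroxyethyl)-4-(3-hydroxy-3-methylbutyl)-3,5-bis(methoxymethoxy)phenol (racemic) | CC(O)c1c(O)cc(OCOC)c(CCC(C)(C)O)c1OCOC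
F2 | step 8 | 1-[2-hydroxy-5-(3-hydroxy-3-methylbutyl)-4,6-bis(methoxymethoxy)phenyl]ethan-1-one | CC(=O)c1c(O)cc(OCOC)c(CCC(C)(C)O)c1OCOC
F3 | step 8 | (E)-3-(dimethylamino)-1-[2-hydroxy-5-(3-hydroxy-3-methylbutyl)-4,6-bis(methoxymethoxy)phenyl]prop-2-en-1-one | CN(C)/C=C/C(=O)c1c(O)cc(OCOC)c(CCC(C)(C)O)c1OCOC
F4 | step 8 | 6-(3-hydroxy-3-methylbutyl)-3-iodo-5,7-bis(methoxymethoxy)-4H-chromen-4-one | COCOc1cc2occ(I)c(=O)c2c(OCOC)c1CCC(C)(C)O
F5 | step 8 | 2-[2,4-bis(methoxymethoxy)-3-(3-methylbut-2-en-1-yl)phenyl]-4,4,5,5-tetramethyl-1,3,2-dioxaborolane | COCOc1ccc(B2OC(C)(C)C(C)(C)O2)c(OCOC)c1CC=C(C)C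
F6 | step 4 | {[4-(2,6-bis(methoxymethoxy)phenyl)-2-methylbutan-2-yl]oxy}triethylsilane | CC[Si](CC)(CC)OC(C)(C)CCc1c(OCOC)cccc1OCOC
F7 | step 4 | {[4-(2,6-bis(methoxymethoxy)-4-(4,4,5,5-tetramethyl-1,3,2-dioxaborolan-2-yl)phenyl)-2-methylbutan-2-yl]oxy}triethylsilane | CC[Si](CC)(CC)OC(C)(C)CCc1c(OCOC)cc(B2OC(C)(C)C(C)(C)O2)cc1OCOC
F8 | step 4 | 3,5-bis(methoxymethoxy)-4-{3-methyl-3-[(triethylsilyl)oxy]butyl}phenol | CC[Si](CC)(CC)OC(C)(C)CCc1c(OCOC)cc(O)cc1OCOC
F9 | step 6 | 1-iodo-2,4-bis(methoxymethoxy)benzene | COCOc1ccc(I)c(OCOC)c1
F10 | step 6 | {[2,4-bis(methoxymethoxy)phenyl]ethynyl}trimethylsilane | COCOc1ccc(C#C[Si](C)(C)C)c(OCOC)c1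
F11 | step 10 | 3-{3-(3-methylbut-2-en-1-yl)-2,4-bis[(trimethylsilyl)oxy]phenyl}-6-{3-methyl-3-[(trimethylsilyl)oxy]butyl}-5,7-bis[(trimethylsilyl)oxy]-4H-chromen-4-one | CC(C)=CCc1c(O[Si](C)(C)C)ccc(-c2coc3cc(O[Si](C)(C)C)c(CCC(C)(C)O[Si](C)(C)C)c(O[Si](C)(C)C)c3c2=O)c1O[Si](C)(C)C
A1 | alternative 1 | (E)-1-{2-[(tert-butyldimethylsilyl)oxy]-5-(3-hydroxy-3-methylbutyl)-4,6-bis(methoxymethoxy)phenyl}-2-[2,4-bis(methoxymethoxy)-3-(3-methylbut-2-en-1-yl)phenyl]-3-ethoxyprop-2-en-1-one | CCO/C=C(/C(=O)c1c(O[Si](C)(C)C(C)(C)C)cc(OCOC)c(CCC(C)(C)O)c1OCOC)c1ccc(OCOC)c(CC=C(C)C)c1OCOC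
A2 | alternative 1 | 4-{4-[(tert-butyldimethylsilyl)oxy]-3-iodo-2,6-bis(methoxymethoxy)phenyl}-2-methylbutan-2-ol | Ic1c(O[Si](C)(C)C(C)(C)C)cc(OCOC)c(CCC(C)(C)O)c1OCOC
A3 | alternative 1 | (E)-{1-[2,4-bis(methoxymethoxy)-3-(3-methylbut-2-en-1-yl)phenyl]-2-ethoxyethenyl}tributylstannane | CCO/C=C(/[Sn](CCCC)(CCCC)CCCC)c1ccc(OCOC)c(CC=C(C)C)c1OCOC
A4 | alternative 2 | 3-[2-hydroxy-3-(3-methylbut-2-en-1-yl)-4-(triisopropylsilyloxy)phenyl]-5,7-bis(methoxymethoxy)-6-{3-methyl-3-[(triethylsilyl)oxy]butyl}-4H-chromen-4-one | CC(C)=CCc1c(O)c(-c2coc3cc(OCOC)c(CCC(C)(C)O[Si](CC)(CC)CC)c(OCOC)c3c2=O)ccc1O[Si](C(C)C)(C(C)C)C(C)C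
A5 | alternative 2 | (E)-3-(4-diazo-3-oxobut-1-en-1-yl)-5,7-bis(methoxymethoxy)-6-{3-methyl-3-[(triethylsilyl)oxy]butyl}-4H-chromen-4-one | [N-]=[N+]=CC(=O)/C=C/c1coc2cc(OCOC)c(CCC(C)(C)O[Si](CC)(CC)CC)c(OCOC)c2c1=O
A6 | alternative 2 | triisopropyl[(5-methylhex-4-en-1-yn-1-yl)oxy]silane | CC(C)=CCC#CO[Si](C(C)C)(C(C)C)C(C)C
A7 | alternative 3 | 3-[2,4-bis(methoxymethoxy)-3-(3-methylbut-2-en-1-yl)phenyl]-5,7-bis(methoxymethoxy)-6-{3-methyl-3-[(triethylsilyl)oxy]butyl}-4H-chromen-4-one | COCOc1ccc(-c2coc3cc(OCOC)c(CCC(C)(C)O[Si](CC)(CC)CC)c(OCOC)c3c2=O)c(OCOC)c1CC=C(C)C
A8 | alternative 3 | 3,5-bis(methoxymethoxy)-4-{3-methyl-3-[(triethylsilyl)oxy]butyl}-2-(trimethylsilyl)phenyl trifluoromethanesulfonate | COCOc1cc(OS(=O)(=O)C(F)(F)F)c([Si](C)(C)C)c(OCOC)c1CCC(C)(C)O[Si](CC)(CC)CC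
A9 | alternative 3 | (E)-2-[2,4-bis(methoxymethoxy)-3-(3-methylbut-2-en-1-yl)phenyl]-3-methoxyprop-2-enoic acid | CO/C=C(/C(=O)O)c1ccc(OCOC)c(CC=C(C)C)c1OCOC
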